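All constants are invented; the rest is arithmetic.

The target and the isomer of the product come from the same two reactants, so the question is how much of each stands at the end of this flask:

starting material 1.0 mM (in portions, 4); solid reagent 0.600 equiv; time 6.0 min; the portions of starting material follow each other after 1.5 s, the first at the start

    solid reagent ⇌ partner, rate k1*(cs1 - [partner]) while solid is left; crystals form when [partner] > cs1 (cs1 = 0.49 mM, k1 = 0.22 s⁻¹)
    starting material + partner ⇌ isomer of the product (K2 = 3000 L mol⁻¹, k2 = 95 L mol⁻¹ s⁻¹)
    starting material + partner ⇌ target (K3 = 1300 L mol⁻¹, k3 = 230 L mol⁻¹ s⁻¹)

- given per volume of solution although it is solid: solid reagent
- at the start none of the solid reagent is in solution
- the reaction counts as stopped when no species that holds the starting material changes by six tenths of a point or more over the second half of the time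
- run time (flask): 6.0 min

1. which holds at 6.0 min: what has brought the reaction to rest, or that it has not come to rest (for what has run out or reacted, a solid counts together with what of it has only dissolved) (it is still moving / the partner has run out first / forward and back rates have come level / all of the starting material has reacted)
2. how much of the starting material has reacted by 6.0 min
3. how much target there is at 6.0 min, in percent of the starting material charged
4. how much isomer of the product there is at 6.0 min, in percent of the starting material charged

Q. What do you write first?

A. The balance of the partner, the limiting reagent by charge at e = 0.600 equiv. Let x be the fraction of the starting material charge bound as target or isomer. Free starting material is then 1 − x, and partner not bound is e − x, both as fractions of that charge.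

Q. May you use equilibrium here?

A. I expect so. The slower way back is the isomer's, with a lifetime of 31.6 s (equilibrium constant over rate constant) against 5.65 s for the target, and the 6.0 min of the run is far longer.

Q. Then reckon.

A. Both products draw on the same pair, so their constants add. The binding number, the sum of the two equilibrium constants times the charge of starting material, is 4.30. The balance reads x = N(1 − x)(e − x), and its root below e is 42.7%.

Q. But the solid is charged above its solubility. Doesn't some stay undissolved and spoil your balance?

A. No, because the unbound partner comes to 17.3% of the charge, while the solubility is 49.0% of it. So the balance needs no term for the solid.

Q. The target has the faster forward step. Why isn't it the main product?

A. Its rate constant is larger, which favours it early, under kinetic control. Its equilibrium constant is smaller, however, and thermodynamic control splits x into 12.9% target and 29.8% isomer, with forward and back rates level.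

The forecast gives the same picture: forward and back rates have come level, with conversion 42.7%, target 12.9% and isomer 29.8%, saying “6 minutes is ample for full equilibrium”.

The flask gives 42.7% conversion, 12.9% target and 29.8% isomer, and its state at the asked time is: forward and back rates have come level. Its target stood at 18.9% after 0.300 min and at 13.1% after 1.20 min. Take now the neighbour flask with 0.60 mM of starting material and the same equivalents. Its binding number is 2.58, and the same balance gives x = 37.1%. That neighbour flask shows a conversion of 37.1%.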